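**Plan**

- Retrosynthesis: the cut order is the aryl–vinyl bond of the cinnamate, the C6–O acyl bond, C5–H/C6–O (from a Δ5 alkene), C4–CH3, ring A at C3–C4 and C4–C5 (C4 = carbon monoxide), and C10–C1 (allyl), which leads back to (R)-carvone.
- Forward: ring B is the carvone ring; allylation makes the C10 quaternary centre; a carbonylative B-alkyl Suzuki cyclisation closes ring A; MeLi, hydroboration, oxidation and reduction give the 4β,6β-diol; acrylation and the Heck coupling add the side chain last.
- Stereochemistry: C7 comes from (R)-carvone and C10 from the Pd/(S)-t-BuPHOX allylation. C4 is set by equatorial (α-face) MeLi attack opposite the axial C10 methyl, C5 by α-face hydroboration, and C6 by α-face hydride delivery to the ketone. The alkene geometry follows from the Heck mechanism.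
- Feature that makes the key event possible: the unsubstituted terminal =CH2 of the O6-acryloyl group, an electron-poor monosubstituted alkene three atoms outside the two cyclohexane rings, and the C–I bond at C3 of unprotected 3-iodophenol. The hindered axial C6–OH therefore only has to accept the smallest acyl group, and the phenol needs no protection.

Key step: step 11

Remark: ring positions are given in eudesmane numbering (C10 = ring-fusion carbon with methyl, C5 = ring-fusion CH, C4 = carbinol carbon, C6 = ester carbon, C7 = isopropyl carbon); β is the face of the C10 methyl. (R)-(−)-Carvone, 3-iodophenol and all reagents are taken as commercial.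

Step 1
Reactants: 1 (R)-(−)-carvone
Product: 2 (5R)-2-methyl-5-(propan-2-yl)cyclohex-2-en-1-one
Conditions: H2 (1 atm), RhCl(PPh3)3 (1 mol%), toluene, 23 °C
Reagents that add atoms: none
Why: Homogeneous hydrogenation with Wilkinson's catalyst should reduce only the unhindered 1,1-disubstituted isopropenyl alkene and leave the conjugated trisubstituted enone and the existing stereocentre (C7 of the target) untouched.

Step 2
Reactants: 2 (5R)-2-methyl-5-(propan-2-yl)cyclohex-2-en-1-one
Product: 4 prop-2-en-1-yl (5R)-2-methyl-5-(propan-2-yl)cyclohex-1-en-1-yl carbonate, via lithium enolate 3 (not isolated)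
Conditions: LiBH(s-Bu)3, THF, −78 °C; then ClCO2CH2CH=CH2, −78 → 0 °C
Reagents that add atoms: allyl chloroformate (C=CCOC(=O)Cl)
Why: Conjugate reduction of the β-unsubstituted enone gives the tetrasubstituted enolate regiospecifically, and O-acylation by the chloroformate (conjugate reduction–enolate trapping) fixes this regiochemistry as the allyl enol carbonate.

Step 3
Reactants: 4 prop-2-en-1-yl (5R)-2-methyl-5-(propan-2-yl)cyclohex-1-en-1-yl carbonate
Product: 5 (2S,5R)-2-methyl-5-(propan-2-yl)-2-(prop-2-en-1-yl)cyclohexan-1-one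
Conditions: Pd2(dba)3 (2.5 mol%), (S)-t-BuPHOX (6 mol%), THF, 25 °C
Reagents that add atoms: none
Why: Decarboxylative asymmetric allylic alkylation (Tsuji–Trost type) recombines the Pd-π-allyl and the enolate inside the chiral PHOX complex; the (S)-ligand, which gives the (S)-ketone in the parent 2-methylcyclohexanone series, should set the quaternary centre as 2S (allyl trans to isopropyl, C10 of the target) under catalyst control.

Step 4
Reactants: 5 (2S,5R)-2-methyl-5-(propan-2-yl)-2-(prop-2-en-1-yl)cyclohexan-1-one
Product: 7 (3S,6S)-6-methyl-3-(propan-2-yl)-6-(prop-2-en-1-yl)cyclohex-1-en-1-yl trifluoromethanesulfonate, via potassium enolate 6 (not isolated)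
Conditions: KHMDS, THF, −78 °C; then PhNTf2, −78 → 0 °C
Reagents that add atoms: N-phenylbis(trifluoromethanesulfonimide) (O=S(=O)(N(c1ccccc1)S(=O)(=O)C(F)(F)F)C(F)(F)F)
Why: Only one α-carbon carries hydrogen, so deprotonation gives a single enolate, which is sulfonylated on oxygen (enol triflate formation) without touching either stereocentre.

Step 5
Reactants: 7 (3S,6S)-6-methyl-3-(propan-2-yl)-6-(prop-2-en-1-yl)cyclohex-1-en-1-yl trifluoromethanesulfonate
Product: 9 (4aR,7S)-4a-methyl-7-(propan-2-yl)-3,4,4a,5,6,7-hexahydronaphthalen-1(2H)-one, via B-alkyl-9-BBN 8 (not isolated)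
Conditions: 9-BBN, THF, 0 → 23 °C; then Pd(PPh3)4 (5 mol%), K3PO4, CO (1 atm), dioxane, 60 °C
Reagents that add atoms: carbon monoxide ([C-]#[O+])
Why: 9-BBN hydroborates only the monosubstituted allyl alkene at its terminus; Pd(0) then inserts into the C–OTf bond, CO insertion gives the acyl-palladium, and intramolecular B-alkyl transmetalation with reductive elimination closes the six-membered ring A (intramolecular carbonylative B-alkyl Suzuki–Miyaura coupling), with CO becoming C4.

Step 6
Reactants: 9 (4aR,7S)-4a-methyl-7-(propan-2-yl)-3,4,4a,5,6,7-hexahydronaphthalen-1(2H)-one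
Product: 10 (1S,4aR,7S)-1,4a-dimethyl-7-(propan-2-yl)-1,2,3,4,4a,5,6,7-octahydronaphthalen-1-ol
Conditions: MeLi, Et2O/THF, −78 °C; H2O quench
Reagents that add atoms: methyllithium ([Li]C)
Why: 1,2-Addition of MeLi to the enone carbonyl; ring A is a chair with the C10 methyl axial and 1,3 to C4, so methyl should enter equatorially from the α face and leave the new hydroxyl axial (4β, 1S).

Step 7
Reactants: 10 (1S,4aR,7S)-1,4a-dimethyl-7-(propan-2-yl)-1,2,3,4,4a,5,6,7-octahydronaphthalen-1-ol
Product: 12 (1S,4aR,7S,8S,8aS)-1,4a-dimethyl-7-(propan-2-yl)decahydronaphthalene-1,8-diol, via alkylborane 11 (not isolated)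
Conditions: BH3·THF (3 equiv), THF, 0 → 23 °C; then NaOH, H2O2, 0 → 40 °C
Reagents that add atoms: hydrogen peroxide (OO)
Why: Hydroboration–oxidation adds H and B syn across C5=C6 with boron at the less substituted C6, from the α face opposite the axial C10 methyl and the C4 borinate, which should set 5α-H (trans ring fusion) together with a 6α-hydroxyl after oxidation with retention.

Step 8
Reactants: 12 (1S,4aR,7S,8S,8aS)-1,4a-dimethyl-7-(propan-2-yl)decahydronaphthalene-1,8-diol
Product: 13 (2S,4aR,8S,8aR)-8-hydroxy-4a,8-dimethyl-2-(propan-2-yl)octahydronaphthalen-1(2H)-one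
Conditions: Dess–Martin periodinane, CH2Cl2, 0 → 23 °C; crude product used directly
Reagents that add atoms: none
Why: Dess–Martin oxidation converts only the secondary alcohol (the tertiary one is inert) under neutral, non-enolising conditions, so the two α-stereocentres C5 and C7 of the new ketone should stay as set.

Step 9
Reactants: 13 (2S,4aR,8S,8aR)-8-hydroxy-4a,8-dimethyl-2-(propan-2-yl)octahydronaphthalen-1(2H)-one
Product: 14 (1S,4aR,7S,8R,8aS)-1,4a-dimethyl-7-(propan-2-yl)decahydronaphthalene-1,8-diol
Conditions: NaBH4, MeOH/THF, −40 → 0 °C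
Reagents that add atoms: none
Why: Hydride reduction of the ketone; the axial C10 methyl and the axial 4β-hydroxyl block the β face, so hydride should attack from the α (equatorial) side and give the axial 6β-alcohol, as in 6-oxo-5α-steroids, at a temperature too low for α-epimerisation.

Step 10
Reactants: 14 (1S,4aR,7S,8R,8aS)-1,4a-dimethyl-7-(propan-2-yl)decahydronaphthalene-1,8-diol
Product: 15 (1R,2S,4aR,8S,8aS)-8-hydroxy-4a,8-dimethyl-2-(propan-2-yl)decahydronaphthalen-1-yl prop-2-enoate
Conditions: CH2=CHCOCl, Et3N, DMAP (cat.), BHT (trace), CH2Cl2, 0 → 23 °C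
Reagents that add atoms: acryloyl chloride (C=CC(=O)Cl)
Why: DMAP-catalysed acylation should take place only at the secondary C6 hydroxyl, the tertiary C4 hydroxyl being unreactive, and acryloyl is the smallest acyl group that this hindered axial alcohol can be asked to accept.

Step 11
Reactants: 15 (1R,2S,4aR,8S,8aS)-8-hydroxy-4a,8-dimethyl-2-(propan-2-yl)decahydronaphthalen-1-yl prop-2-enoate; 16 3-iodophenol
Product: 17 (1R,2S,4aR,8S,8aS)-8-hydroxy-4a,8-dimethyl-2-(propan-2-yl)decahydronaphthalen-1-yl (2E)-3-(3-hydroxyphenyl)prop-2-enoate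
Conditions: Pd(OAc)2 (5 mol%), P(o-tol)3 (10 mol%), Et3N, MeCN, 80 °C
Reagents that add atoms: none
Why: Mizoroki–Heck arylation: Pd(0) inserts into the C–I bond of 16, the aryl–palladium adds syn across the acrylate C=C with the aryl group going to the unsubstituted terminal carbon, and syn β-hydride elimination followed by loss of HI to the base returns Pd(0). The closest known reaction type is the Heck coupling of aryl iodides, unprotected iodophenols included, with acrylate esters to give cinnamates. No ring is closed and no stereocentre is formed; the only new stereo-element is the alkene geometry, which should be E because insertion and elimination are both syn and the eliminating conformer holds aryl and ester anti. The step needs β-regioselectivity and chemoselectivity: the polarised monosubstituted acrylate directs the aryl group to the terminal CH2, and the substrate offers no other alkene or halide, while the tertiary C4 hydroxyl and the phenol are inert to Pd(0) and Et3N. Because the reacting alkene lies three atoms outside the congested decalin, the coupling should be indifferent to the hindrance at C6, and the free phenol makes protecting-group steps unnecessary.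

**Compound list**

1 | (R)-(−)-carvone, (5R)-2-methyl-5-(prop-1-en-2-yl)cyclohex-2-en-1-one | CC(=C)[C@@H]1CC=C(C)C(=O)C1 | starting material
2 | (5R)-2-methyl-5-(propan-2-yl)cyclohex-2-en-1-one (carvotanacetone) | CC(C)[C@@H]1CC=C(C)C(=O)C1 | intermediate
3 | lithium (5R)-2-methyl-5-(propan-2-yl)cyclohex-1-en-1-olate | CC(C)[C@@H]1CCC(C)=C([O-])C1.[Li+] | intermediate
4 | prop-2-en-1-yl (5R)-2-methyl-5-(propan-2-yl)cyclohex-1-en-1-yl carbonate | CC(C)[C@@H]1CCC(C)=C(OC(=O)OCC=C)C1 | intermediate
5 | (2S,5R)-2-methyl-5-(propan-2-yl)-2-(prop-2-en-1-yl)cyclohexan-1-one | CC(C)[C@@H]1CC[C@@](C)(CC=C)C(=O)C1 | intermediate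
6 | potassium (3S,6S)-6-methyl-3-(propan-2-yl)-6-(prop-2-en-1-yl)cyclohex-1-en-1-olate | CC(C)[C@@H]1CC[C@@](C)(CC=C)C([O-])=C1.[K+] | intermediate
7 | (3S,6S)-6-methyl-3-(propan-2-yl)-6-(prop-2-en-1-yl)cyclohex-1-en-1-yl trifluoromethanesulfonate | CC(C)[C@@H]1CC[C@@](C)(CC=C)C(OS(=O)(=O)C(F)(F)F)=C1 | intermediate
8 | 9-{3-[(1R,4S)-1-methyl-4-(propan-2-yl)-2-{[(trifluoromethyl)sulfonyl]oxy}cyclohex-2-en-1-yl]propyl}-9-borabicyclo[3.3.1]nonane | CC(C)[C@@H]1CC[C@@](C)(CCCB2C3CCCC2CCC3)C(OS(=O)(=O)C(F)(F)F)=C1 | intermediate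
9 | (4aR,7S)-4a-methyl-7-(propan-2-yl)-3,4,4a,5,6,7-hexahydronaphthalen-1(2H)-one | CC(C)[C@@H]1CC[C@@]2(C)CCCC(=O)C2=C1 | intermediate
10 | (1S,4aR,7S)-1,4a-dimethyl-7-(propan-2-yl)-1,2,3,4,4a,5,6,7-octahydronaphthalen-1-ol | CC(C)[C@@H]1CC[C@@]2(C)CCC[C@](C)(O)C2=C1 | intermediate
11 | 6α-boryl-4β-(boryloxy)-5α-eudesmane (alkylborane from syn addition on the α face; 7β-isopropyl, 10β-methyl) | CC(C)[C@@H]1CC[C@@]2(C)CCC[C@](C)(OB)[C@@H]2[C@H]1B | intermediate
12 | (1S,4aR,7S,8S,8aS)-1,4a-dimethyl-7-(propan-2-yl)decahydronaphthalene-1,8-diol (4β,6α-diol) | CC(C)[C@@H]1CC[C@@]2(C)CCC[C@](C)(O)[C@@H]2[C@H]1O | intermediate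
13 | (2S,4aR,8S,8aR)-8-hydroxy-4a,8-dimethyl-2-(propan-2-yl)octahydronaphthalen-1(2H)-one | CC(C)[C@@H]1CC[C@@]2(C)CCC[C@](C)(O)[C@@H]2C1=O | intermediate
14 | (1S,4aR,7S,8R,8aS)-1,4a-dimethyl-7-(propan-2-yl)decahydronaphthalene-1,8-diol (4β,6β-diol) | CC(C)[C@@H]1CC[C@@]2(C)CCC[C@](C)(O)[C@@H]2[C@@H]1O | intermediate
15 | (1R,2S,4aR,8S,8aS)-8-hydroxy-4a,8-dimethyl-2-(propan-2-yl)decahydronaphthalen-1-yl prop-2-enoate | CC(C)[C@@H]1CC[C@@]2(C)CCC[C@](C)(O)[C@@H]2[C@@H]1OC(=O)C=C | intermediate
16 | 3-iodophenol | Oc1cccc(I)c1 | starting material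
17 | (1R,2S,4aR,8S,8aS)-8-hydroxy-4a,8-dimethyl-2-(propan-2-yl)decahydronaphthalen-1-yl (2E)-3-(3-hydroxyphenyl)prop-2-enoate | CC(C)[C@@H]1CC[C@@]2(C)CCC[C@](C)(O)[C@@H]2[C@@H]1OC(=O)/C=C/c1cccc(O)c1 | target

**Step count**

Total: 11 steps. Longest linear sequence: 11 steps (1 to 17); 16 enters in the last step.

**Steps most likely to fail**

Step 5. The acyl-palladium may be bypassed: direct alkyl–vinyl coupling without CO uptake would close a five-membered ring, and protodeboronation or β-hydride elimination of the alkylborane would stop the sequence. The fallback sets out from 7 and builds ring A in three operations. Carbonylative Stille coupling of 7 with tributyl(vinyl)stannane (Pd(PPh3)4, LiCl, CO 1 atm, THF, 55 °C) should give the cross-conjugated divinyl ketone 1-[(3S,6S)-6-methyl-3-(propan-2-yl)-6-(prop-2-en-1-yl)cyclohex-1-en-1-yl]prop-2-en-1-one F1. Ring-closing metathesis between its vinyl ketone and allyl groups (Grubbs second-generation catalyst, CH2Cl2, 40 °C) should give the dienone (4aS,7S)-4a-methyl-7-(propan-2-yl)-4a,5,6,7-tetrahydronaphthalen-1(4H)-one F2. Hydrogenation of its disubstituted alkene only (H2, RhCl(PPh3)3) comes back to the route at 9.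

Step 7. Facial selectivity may be eroded if the borinate formed at the C4 oxygen delivers boron to the β face, and addition to an alkene flanked by two fully substituted carbons may be slow. The fallback sets out from 10 and uses the hydroxyl group as a director. Vanadium-catalysed epoxidation (VO(acac)2, t-BuOOH, CH2Cl2, 0 °C) should give the syn epoxy alcohol 5β,6β-epoxy-5β-eudesman-4β-ol F3. A Lewis acid (BF3·OEt2, CH2Cl2, −78 °C) then opens it at the tertiary C5, and the 1,2-shift of the C6 hydrogen across the α face (Meinwald rearrangement) gives the 5α-H ketone directly. The fallback comes back to the route at 13 and leaves out 12.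

Step 10. Acylation of the axial hydroxyl, flanked by the isopropyl group and 1,3-diaxial to the C10 methyl, may be slow enough for acryloyl chloride to be lost to polymerisation and to conjugate addition of chloride or amine. The fallback sets out from 14 and masks the alkene. Acylation with 3-chloropropanoyl chloride (pyridine, DMAP, CH2Cl2) should give (1R,2S,4aR,8S,8aS)-8-hydroxy-4a,8-dimethyl-2-(propan-2-yl)decahydronaphthalen-1-yl 3-chloropropanoate F4. Elimination of HCl with Et3N (CH2Cl2, 23 °C) comes back to the route at 15.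

**Further compounds**

F1 | step 5 | 1-[(3S,6S)-6-methyl-3-(propan-2-yl)-6-(prop-2-en-1-yl)cyclohex-1-en-1-yl]prop-2-en-1-one | CC(C)[C@@H]1CC[C@@](C)(CC=C)C(C(=O)C=C)=C1
F2 | step 5 | (4aS,7S)-4a-methyl-7-(propan-2-yl)-4a,5,6,7-tetrahydronaphthalen-1(4H)-one | CC(C)[C@@H]1CC[C@@]2(C)CC=CC(=O)C2=C1
F3 | step 7 | 5β,6β-epoxy-5β-eudesman-4β-ol (4α-methyl, 7β-isopropyl, 10β-methyl) | CC(C)[C@@H]1CC[C@@]2(C)CCC[C@](C)(O)[C@]23O[C@@H]31
F4 | step 10 | (1R,2S,4aR,8S,8aS)-8-hydroxy-4a,8-dimethyl-2-(propan-2-yl)decahydronaphthalen-1-yl 3-chloropropanoate | CC(C)[C@@H]1CC[C@@]2(C)CCC[C@](C)(O)[C@@H]2[C@@H]1OC(=O)CCCl
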